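**Strategy.** The target is divided at the aryl–C2 bond of the upper dihydrobenzofuran into a lower bis(dihydrobenzofuran) arylzinc and an upper lactol acetate. The upper half rests on one disconnection: ring A, the 1,3-dioxygenated benzene within the seven-membered ring, holds C-a (the anisyl-bearing methine) and C-b (the methine shared with the upper dihydrobenzofuran) on neighbouring carbons, with its oxygen next to the C-a attachment. This is the imprint of 3,5-dimethoxybenzyne inserted into the C1–C2 bond of a 2-indanone-1-carboxylate: one operation forms both aryl–carbon bonds and expands the five-membered ring to the dibenzocycloheptanone. The precursor is methyl 5,7-bis(benzyloxy)-2-oxoindane-1-carboxylate, an enolised β-ketoester.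

Key step: step 8

Labels: C-a = ArCH and C-c = CHOH of the seven-membered ring; C-b and C-d = C3 and C2 of the upper dihydrobenzofuran; ring A = resorcinol ring joining C-a and C-b; ring B = benzo ring of the upper dihydrobenzofuran; ring C and ring D = benzo rings of the middle and lower dihydrobenzofurans; ring E = 3,5-dioxygenated phenyl ring.

Remark: the two oxygens of ring B are carried as benzyl ethers, because a methyl ether at the lactone-forming oxygen could not be cleaved selectively beside the other aryl methyl ethers.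

Assumption: the sense of induction of IpcBH2 and of Rh2(R-PTAD)4 is taken from 1-arylcycloalkenes and from 2-benzyloxyphenyl aryl diazomethanes; if an assignment shows the opposite sense, the antipodal reagent is used.

**Aryne precursor**

Step 1
Reactants: 1 3,5-dimethoxyphenol
Product: 2 3,5-dimethoxyphenyl N-isopropylcarbamate
Conditions: i-PrNCO, Et3N (cat.), CH2Cl2, rt
Reagents that add atoms: isopropyl isocyanate, CC(C)N=C=O
Why: Carbamoylation of the phenol by addition to the isocyanate installs a removable directing group for ortho-metalation.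

Step 2
Reactants: 2 3,5-dimethoxyphenyl N-isopropylcarbamate
Product: 6 3,5-dimethoxy-2-(trimethylsilyl)phenyl N-isopropylcarbamate, via N-silyl carbamate 3 (not isolated), via aryllithium 4 (not isolated), via disilyl carbamate 5 (not isolated)
Conditions: TBSOTf, TMEDA, Et2O, 0 °C to rt; n-BuLi, TMEDA, −78 °C; Me3SiCl, −78 °C to rt; aq. NaHSO4
Reagents that add atoms: chlorotrimethylsilane, C[Si](C)(C)Cl
Why: Directed ortho-metalation: after in-situ N-silylation the carbamate and the neighbouring methoxy group jointly direct lithiation to the carbon between them, Me3SiCl traps the aryllithium, and the N–Si bond is hydrolysed on work-up.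

Step 3
Reactants: 6 3,5-dimethoxy-2-(trimethylsilyl)phenyl N-isopropylcarbamate
Product: 8 3,5-dimethoxy-2-(trimethylsilyl)phenyl trifluoromethanesulfonate, via phenol 7 (not isolated)
Conditions: DBU, Et2NH, MeCN, 40 °C; then PhNTf2, rt
Reagents that add atoms: N-phenylbis(trifluoromethanesulfonimide), O=S(=O)(N(c1ccccc1)S(=O)(=O)C(F)(F)F)C(F)(F)F
Why: Base-induced E1cB loss of isopropyl isocyanate (trapped by Et2NH as the urea) frees the phenoxide, which is triflated in the same flask, the usual end of an ortho-silyl aryl triflate synthesis.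

**Ketoester**

Step 4
Reactants: 9 3,5-dihydroxyphenylacetic acid
Product: 11 3,5-bis(benzyloxy)phenylacetic acid, via benzyl ester 10 (not isolated)
Conditions: BnBr, K2CO3, DMF, 60 °C; then NaOH, MeOH–H2O, 60 °C; aq. HCl
Reagents that add atoms: benzyl bromide, BrCc1ccccc1
Why: Williamson benzylation of both phenols (and of the acid) followed by saponification of the benzyl ester gives an acid whose ring oxygens can later be unmasked without touching methyl ethers.

Step 5
Reactants: 11 3,5-bis(benzyloxy)phenylacetic acid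
Product: 13 methyl 4-[3,5-bis(benzyloxy)phenyl]-3-oxobutanoate, via acyl imidazolide 12 (not isolated)
Conditions: 1,1'-carbonyldiimidazole, THF, rt; then KO2CCH2CO2Me, MgCl2, Et3N, THF, rt to 50 °C; aq. HCl
Reagents that add atoms: potassium methyl malonate, COC(=O)CC(=O)[O-].[K+]
Why: Masamune–Brooks homologation: the acyl imidazolide acylates the magnesium malonate and decarboxylation on acidification gives the β-ketoester.

Step 6
Reactants: 13 methyl 4-[3,5-bis(benzyloxy)phenyl]-3-oxobutanoate
Product: 14 methyl 4-[3,5-bis(benzyloxy)phenyl]-2-diazo-3-oxobutanoate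
Conditions: 4-acetamidobenzenesulfonyl azide, Et3N, MeCN, 0 °C to rt
Reagents that add atoms: 4-acetamidobenzenesulfonyl azide, CC(=O)Nc1ccc(cc1)S(=O)(=O)N=[N+]=[N-]
Why: Regitz diazo transfer to the doubly activated methylene.

Step 7
Reactants: 14 methyl 4-[3,5-bis(benzyloxy)phenyl]-2-diazo-3-oxobutanoate
Product: 15 methyl 5,7-bis(benzyloxy)-2-oxoindane-1-carboxylate (racemic; largely enol)
Conditions: Rh2(OAc)4 (1 mol%), CH2Cl2, rt
Reagents that add atoms: none
Why: Rhodium-carbenoid aromatic C–H insertion (a formal intramolecular Friedel–Crafts alkylation) closes the five-membered ring at either of the two equivalent, doubly activated ortho positions of the symmetric ring, so no regiochemical question arises.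

**Key step**

Step 8
Reactants: 15 methyl 5,7-bis(benzyloxy)-2-oxoindane-1-carboxylate; 8 3,5-dimethoxy-2-(trimethylsilyl)phenyl trifluoromethanesulfonate
Product: 17 methyl 6,8-bis(benzyloxy)-1,3-dimethoxy-11-oxo-10,11-dihydro-5H-dibenzo[a,d][7]annulene-5-carboxylate (racemic), via aryne 16 (not isolated)
Conditions: CsF, MeCN, 80 °C
Reagents that add atoms: none
Why: Fluoride removes the silyl group of 8 and triflate leaves, giving 3,5-dimethoxybenzyne 16, whose carbon meta to the flanking methoxy group is attacked by the enol(ate) carbon C1 of 15, the usual polarisation of a 3-alkoxybenzyne because the developing aryl anion sits next to the inductively withdrawing oxygen. That aryl anion, ortho to the methoxy group, adds to the C2 ketone to give a benzocyclobutenoxide, and retro-aldol cleavage of the old C1–C2 bond leaves the ester enolate and an aryl ketone. The closest known reaction is the aryne acyl-alkylation of β-ketoesters, including the ring expansion of 2-indanone-1-carboxylates to dibenzocycloheptanones. The seven-membered ring is closed by two-carbon ring expansion of the five-membered ring (four-membered closure onto the ketone, then fragmentation), not by a direct cyclisation, so no ring-size preference has to be overcome. No stereocentre is controlled here: the ester-bearing carbon (C-b) is formed racemic and enolisable and is fixed later. The one selectivity needed is the regiochemistry of insertion (ester carbon meta and acyl carbon ortho to the 3-methoxy group), which the methoxy group of the aryne secures, while the strongly enolised C1 of 15 favours C- over O-arylation.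

**Upper fragment**

Step 9
Reactants: 17 dibenzocycloheptanone ester
Product: 19 methyl 6,8-bis(benzyloxy)-1,3-dimethoxy-11-(trifluoromethylsulfonyloxy)-5H-dibenzo[a,d][7]annulene-5-carboxylate, via potassium enolate 18 (not isolated)
Conditions: KN(SiMe3)2, THF, −78 °C; PhNTf2, −78 to 0 °C
Reagents that add atoms: N-phenylbis(trifluoromethanesulfonimide), O=S(=O)(N(c1ccccc1)S(=O)(=O)C(F)(F)F)C(F)(F)F
Why: Enol triflate formation: the ketone has a single enolisable, benzylic methylene that is more acidic than the diarylacetate C–H, and the enolate is trapped on oxygen.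

Step 10
Reactants: 19 enol triflate; 20 4-methoxyphenylboronic acid
Product: 21 methyl 6,8-bis(benzyloxy)-1,3-dimethoxy-11-(4-methoxyphenyl)-5H-dibenzo[a,d][7]annulene-5-carboxylate
Conditions: Pd(PPh3)4 (5 mol%), K3PO4, dioxane–H2O, 80 °C
Reagents that add atoms: none
Why: Suzuki–Miyaura coupling of the enol triflate places the anisyl group on the former ketone carbon (C-a) and fixes the C-a=C-c double bond in the ring.

Step 11
Reactants: 21 alkene ester
Product: 23 alkene lactone (3-aryl-benzofuran-2(3H)-one with free 8-hydroxyl; racemic at C-b), via diphenol ester 22 (not isolated)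
Conditions: BCl3, C6HMe5, CH2Cl2, −78 °C; MeOH; then PPTS (cat.), toluene, 80 °C
Reagents that add atoms: none
Why: Lewis-acid debenzylation with pentamethylbenzene as cation scavenger cleaves benzyl but not methyl aryl ethers and spares the alkene, and the phenol freed next to the ester carbon closes the five-membered aryl lactone under mild acid.

Step 12
Reactants: 23 alkene lactone
Product: 24 bis(tert-butyldimethylsilyl) derivative (2-silyloxybenzofuran with 8-silyloxy group; C-b planar)
Conditions: TBSOTf, Et3N, CH2Cl2, 0 °C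
Reagents that add atoms: tert-butyldimethylsilyl trifluoromethanesulfonate, CC(C)(C)[Si](C)(C)OS(=O)(=O)C(F)(F)F
Why: O-silylation of the very acidic 3-aryl-benzofuranone and of the phenol gives the aromatic 2-silyloxybenzofuran, which deletes the labile stereocentre C-b before the asymmetric step.

Step 13
Reactants: 24 bis(silyl) alkene
Product: 26 hydroxy lactone (C-a R; C-b R; C-c S), via alkylborane 25 (not isolated)
Conditions: IpcBH2 (from (−)-α-pinene), THF, −25 to 0 °C; NaOH, H2O2, THF–H2O, 0 °C to rt; aq. HCl, rt; then DBU (cat.), CH2Cl2, rt, argon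
Reagents that add atoms: hydrogen peroxide, OO
Why: Asymmetric hydroboration–oxidation: with C-b flattened and the tub-shaped ring inverting freely, the alkene carries no resident stereocentre, so the isopinocampheyl group alone selects the face and syn addition with boron on the less substituted carbon sets C-a (R) and C-c (S) with H and OH cis; alkaline peroxide also removes both silyl groups, acid recloses the lactone, and catalytic DBU equilibrates the acidic C-b to the epimer (R) in which the anisyl group is pseudo-axial and clear of the ortho-methoxy group of ring A, which is the relative configuration of the target.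

Step 14
Reactants: 26 hydroxy lactone
Product: 28 lactol triacetate (anomeric mixture at C-d), via aluminium hemiacetal 27 (not isolated)
Conditions: i-Bu2AlH, CH2Cl2, −78 °C; Ac2O, pyridine, DMAP, −78 to 0 °C
Reagents that add atoms: acetic anhydride, CC(=O)OC(C)=O
Why: Reductive acetylation: low-temperature hydride addition to the aryl lactone gives a stable aluminium hemiacetal that is acetylated in situ together with the two other aluminium alkoxides, so the open, enolisable hydroxy aldehyde never forms and C-b is from here on configurationally fixed.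

**Lower fragment**

Step 15
Reactants: 29 1-bromo-3,5-dimethoxybenzene; 30 3,5-dimethoxybenzoyl chloride
Product: 32 (2-bromo-6-hydroxy-4-methoxyphenyl)(3,5-dimethoxyphenyl)methanone, via methoxy ketone 31 (not isolated)
Conditions: AlCl3 (2.5 equiv), CH2Cl2, 0 °C to reflux; aq. HCl
Reagents that add atoms: none
Why: Friedel–Crafts acylation at the position para to one methoxy group and ortho to the other (next to bromine, the site at which this arene is also formylated), followed by chelation-driven AlCl3 cleavage of only the methoxy group ortho to the new ketone.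

Step 16
Reactants: 32 hydroxy ketone
Product: 33 [2-bromo-4-methoxy-6-(4-methoxybenzyloxy)phenyl](3,5-dimethoxyphenyl)methanone
Conditions: 4-methoxybenzyl chloride, K2CO3, Bu4NI (cat.), DMF, 60 °C
Reagents that add atoms: 4-methoxybenzyl chloride, COc1ccc(CCl)cc1
Why: Williamson etherification; the 4-methoxybenzyl group supplies the future C2 carbon of ring D's dihydrofuran and its aryl group.

Step 17
Reactants: 33 benzyloxy ketone
Product: 34 hydrazone of 33
Conditions: N2H4·H2O, AcOH (cat.), n-BuOH, 110 °C
Reagents that add atoms: hydrazine, NN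
Why: Hydrazone condensation of the di-ortho-substituted benzophenone under forcing conditions; either hydrazone isomer leads to the same diazo compound.

Step 18
Reactants: 34 hydrazone
Product: 36 (2S,3R)-4-bromo-3-(3,5-dimethoxyphenyl)-6-methoxy-2-(4-methoxyphenyl)-2,3-dihydrobenzofuran (cis), via diazo compound 35 (not isolated)
Conditions: MnO2, CH2Cl2, 0 °C; filter; Rh2(R-PTAD)4 (1 mol%), CH2Cl2, −20 °C to rt
Reagents that add atoms: none
Why: Oxidation to the diaryldiazomethane and enantioselective intramolecular C–H insertion of the donor/donor rhodium carbene into the benzylic ether C–H: the chiral carboxylate ligands set C3 (R) and the concerted insertion gives the 2,3-cis ring.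

Step 19
Reactants: 37 5-bromo-2-hydroxybenzaldehyde
Product: 38 5-bromo-2-(4-methoxybenzyloxy)benzaldehyde
Conditions: 4-methoxybenzyl chloride, K2CO3, DMF, rt
Reagents that add atoms: 4-methoxybenzyl chloride, COc1ccc(CCl)cc1
Why: Williamson etherification of the phenol.

Step 20
Reactants: 36 cis bromide; 38 5-bromo-2-(4-methoxybenzyloxy)benzaldehyde
Product: 40 diaryl carbinol (mixture at the carbinol carbon), via aryllithium 39 (not isolated)
Conditions: t-BuLi (2.1 equiv), THF, −78 °C; then 38, −78 °C; aq. NH4Cl
Reagents that add atoms: none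
Why: Bromine–lithium exchange and 1,2-addition of the aryllithium to the aldehyde, which is far faster than exchange with the aryl bromide of 38; the carbinol stereocentre is removed in the next step.

Step 21
Reactants: 40 diaryl carbinol
Product: 41 diaryl ketone
Conditions: MnO2 (activated), CH2Cl2, rt
Reagents that add atoms: none
Why: MnO2 oxidation of the benzhydrol to the benzophenone.

Step 22
Reactants: 41 diaryl ketone
Product: 42 hydrazone of 41
Conditions: N2H4·H2O, AcOH (cat.), EtOH, 80 °C
Reagents that add atoms: hydrazine, NN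
Why: Hydrazone condensation of a 2,2'-disubstituted benzophenone.

Step 23
Reactants: 42 hydrazone
Product: 44 (2S,3R)-5-bromo-3-[(2S,3R)-3-(3,5-dimethoxyphenyl)-6-methoxy-2-(4-methoxyphenyl)-2,3-dihydrobenzofuran-4-yl]-2-(4-methoxyphenyl)-2,3-dihydrobenzofuran (both rings cis), via diazo compound 43 (not isolated)
Conditions: MnO2, CH2Cl2, 0 °C; filter; Rh2(R-PTAD)4 (1 mol%), CH2Cl2, −20 °C to rt
Reagents that add atoms: none
Why: Second donor/donor carbene C–H insertion under catalyst control sets C3 (R) of the ring C dihydrofuran and gives the cis ring, the alternative C–H bonds on the existing dihydrobenzofuran leading only to strained four-membered or peri-fused rings.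

Step 24
Reactants: 44 cis,cis bromide
Product: 45 (2R,3R)-5-bromo-3-[(2R,3R)-3-(3,5-dimethoxyphenyl)-6-methoxy-2-(4-methoxyphenyl)-2,3-dihydrobenzofuran-4-yl]-2-(4-methoxyphenyl)-2,3-dihydrobenzofuran (both rings trans)
Conditions: CF3CO2H, CH2Cl2 (dilute), 0 °C, short contact; aq. NaHCO3
Reagents that add atoms: none
Why: Acid-mediated epimerisation: the acid reversibly ionises each aryl C2–O bond to a 4-methoxybenzyl cation and reclosure gives the more stable 2,3-trans rings, inverting only C2 in both rings (to R) while C3 is untouched.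

**Union and end game**

Step 25
Reactants: 45 trans,trans bromide; 28 lactol triacetate
Product: 48 coupled diacetate (C-d R), via aryllithium 46 (not isolated), via arylzinc bromide 47 (not isolated)
Conditions: t-BuLi (2.1 equiv), THF, −78 °C; ZnBr2, −78 °C to rt; solvent change to toluene; then 28, BF3·OEt2, −40 to 0 °C
Reagents that add atoms: none
Why: Arylation of a cyclic oxocarbenium ion by an arylzinc, as in C-aryl glycoside synthesis: BF3 ionises the anomeric acetate and the aryl group is delivered to the face of the planar ion opposite ring A on C-b, which sets C-d (R) trans to C-b, while the low basicity of the zinc reagent lets addition outrun loss of the C-b proton.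

Step 26
Reactants: 48 coupled diacetate
Product: 49 octamethyl ether of the target with free ring B phenol and free C-c hydroxyl
Conditions: K2CO3, MeOH–THF, rt to 40 °C
Reagents that add atoms: none
Why: Zemplén-type methanolysis removes the aryl acetate and the secondary acetate without touching any ether.

Step 27
Reactants: 49 octamethyl ether
Product: 50 CNP0132116.1
Conditions: BBr3, CH2Cl2, −78 to 0 °C; MeOH, 0 °C; aq. NaHCO3
Reagents that add atoms: none
Why: Lewis-acid cleavage of the eight aryl methyl ethers with BBr3 at low temperature, the usual last step for permethylated resveratrol oligomers; any reversible opening of a 2-aryl-dihydrobenzofuran recloses to the trans ring and no stereocentre is otherwise touched.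

**Compound list**

1 | 3,5-dimethoxyphenol | COc1cc(O)cc(OC)c1 | starting material
2 | 3,5-dimethoxyphenyl N-isopropylcarbamate | COc1cc(OC)cc(OC(=O)NC(C)C)c1 | intermediate
3 | N-silyl carbamate | COc1cc(OC)cc(OC(=O)N(C(C)C)[Si](C)(C)C(C)(C)C)c1 | intermediate
4 | aryllithium of 3 | [Li]c1c(OC)cc(OC)cc1OC(=O)N(C(C)C)[Si](C)(C)C(C)(C)C | intermediate
5 | disilyl carbamate | C[Si](C)(C)c1c(OC)cc(OC)cc1OC(=O)N(C(C)C)[Si](C)(C)C(C)(C)C | intermediate
6 | 3,5-dimethoxy-2-(trimethylsilyl)phenyl N-isopropylcarbamate | C[Si](C)(C)c1c(OC)cc(OC)cc1OC(=O)NC(C)C | intermediate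
7 | 3,5-dimethoxy-2-(trimethylsilyl)phenol | C[Si](C)(C)c1c(O)cc(OC)cc1OC | intermediate
8 | 3,5-dimethoxy-2-(trimethylsilyl)phenyl trifluoromethanesulfonate | COc1cc(OC)c([Si](C)(C)C)c(OS(=O)(=O)C(F)(F)F)c1 | intermediate
9 | 3,5-dihydroxyphenylacetic acid | OC(=O)Cc1cc(O)cc(O)c1 | starting material
10 | benzyl 3,5-bis(benzyloxy)phenylacetate | O=C(Cc1cc(OCc2ccccc2)cc(OCc2ccccc2)c1)OCc1ccccc1 | intermediate
11 | 3,5-bis(benzyloxy)phenylacetic acid | OC(=O)Cc1cc(OCc2ccccc2)cc(OCc2ccccc2)c1 | intermediate
12 | acyl imidazolide of 11 | O=C(Cc1cc(OCc2ccccc2)cc(OCc2ccccc2)c1)n1ccnc1 | intermediate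
13 | methyl 4-[3,5-bis(benzyloxy)phenyl]-3-oxobutanoate | COC(=O)CC(=O)Cc1cc(OCc2ccccc2)cc(OCc2ccccc2)c1 | intermediate
14 | methyl 4-[3,5-bis(benzyloxy)phenyl]-2-diazo-3-oxobutanoate | COC(=O)C(=[N+]=[N-])C(=O)Cc1cc(OCc2ccccc2)cc(OCc2ccccc2)c1 | intermediate
15 | methyl 5,7-bis(benzyloxy)-2-oxoindane-1-carboxylate (racemic) | COC(=O)C1C(=O)Cc2cc(OCc3ccccc3)cc(OCc3ccccc3)c21 | intermediate
16 | 3,5-dimethoxybenzyne | COC1=CC#CC(OC)=C1 | intermediate
17 | methyl 6,8-bis(benzyloxy)-1,3-dimethoxy-11-oxo-10,11-dihydro-5H-dibenzo[a,d][7]annulene-5-carboxylate (racemic) | COC(=O)C1c2cc(OC)cc(OC)c2C(=O)Cc2cc(OCc3ccccc3)cc(OCc3ccccc3)c21 | intermediate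
18 | potassium enolate of 17 | COC(=O)C1c2cc(OC)cc(OC)c2C([O-])=Cc2cc(OCc3ccccc3)cc(OCc3ccccc3)c21.[K+] | intermediate
19 | enol triflate of 17 | COC(=O)C1c2cc(OC)cc(OC)c2C(OS(=O)(=O)C(F)(F)F)=Cc2cc(OCc3ccccc3)cc(OCc3ccccc3)c21 | intermediate
20 | 4-methoxyphenylboronic acid | COc1ccc(B(O)O)cc1 | starting material
21 | methyl 6,8-bis(benzyloxy)-1,3-dimethoxy-11-(4-methoxyphenyl)-5H-dibenzo[a,d][7]annulene-5-carboxylate (racemic) | COC(=O)C1c2cc(OC)cc(OC)c2C(c2ccc(OC)cc2)=Cc2cc(OCc3ccccc3)cc(OCc3ccccc3)c21 | intermediate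
22 | methyl 6,8-dihydroxy-1,3-dimethoxy-11-(4-methoxyphenyl)-5H-dibenzo[a,d][7]annulene-5-carboxylate | COC(=O)C1c2cc(OC)cc(OC)c2C(c2ccc(OC)cc2)=Cc2cc(O)cc(O)c21 | intermediate
23 | alkene lactone: carboxyl of 22 closed onto the 6-oxygen, free 8-hydroxyl (racemic at C-b) | O=C1Oc2cc(O)cc3C=C(c4ccc(OC)cc4)c4c(OC)cc(OC)cc4C1c23 | intermediate
24 | bis(tert-butyldimethylsilyl) derivative of 23 (2-silyloxybenzofuran, 8-silyloxy) | CC(C)(C)[Si](C)(C)Oc1oc2cc(O[Si](C)(C)C(C)(C)C)cc3C=C(c4ccc(OC)cc4)c4c(OC)cc(OC)cc4-c1c23 | intermediate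
25 | alkyl(isopinocampheyl)borane, boron on C-c | COc1ccc([C@@H]2c3c(OC)cc(OC)cc3-c3c4c(cc(O[Si](C)(C)C(C)(C)C)cc4[C@H]2[BH]C2CC5CC(C5(C)C)C2C)oc3O[Si](C)(C)C(C)(C)C)cc1 | intermediate
26 | hydroxy lactone (C-a R, C-b R, C-c S) | COc1ccc([C@@H]2c3c(OC)cc(OC)cc3[C@@H]3c4c(cc(O)cc4[C@H]2O)OC3=O)cc1 | intermediate
27 | aluminium hemiacetal of 26 (tris(diisobutylaluminium) alkoxide) | COc1ccc([C@@H]2c3c(OC)cc(OC)cc3[C@@H]3c4c(cc(O[Al](CC(C)C)CC(C)C)cc4[C@H]2O[Al](CC(C)C)CC(C)C)OC3O[Al](CC(C)C)CC(C)C)cc1 | intermediate
28 | lactol triacetate (anomeric mixture at C-d) | COc1ccc([C@@H]2c3c(OC)cc(OC)cc3[C@@H]3c4c(cc(OC(C)=O)cc4[C@H]2OC(C)=O)OC3OC(C)=O)cc1 | intermediate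
29 | 1-bromo-3,5-dimethoxybenzene | COc1cc(Br)cc(OC)c1 | starting material
30 | 3,5-dimethoxybenzoyl chloride | COc1cc(cc(OC)c1)C(Cl)=O | starting material
31 | (2-bromo-4,6-dimethoxyphenyl)(3,5-dimethoxyphenyl)methanone | COc1cc(OC)cc(c1)C(=O)c1c(OC)cc(OC)cc1Br | intermediate
32 | (2-bromo-6-hydroxy-4-methoxyphenyl)(3,5-dimethoxyphenyl)methanone | COc1cc(OC)cc(c1)C(=O)c1c(O)cc(OC)cc1Br | intermediate
33 | [2-bromo-4-methoxy-6-(4-methoxybenzyloxy)phenyl](3,5-dimethoxyphenyl)methanone | COc1ccc(COc2cc(OC)cc(Br)c2C(=O)c2cc(OC)cc(OC)c2)cc1 | intermediate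
34 | hydrazone of 33 | COc1ccc(COc2cc(OC)cc(Br)c2C(=NN)c2cc(OC)cc(OC)c2)cc1 | intermediate
35 | diaryldiazomethane from 34 | COc1ccc(COc2cc(OC)cc(Br)c2C(=[N+]=[N-])c2cc(OC)cc(OC)c2)cc1 | intermediate
36 | (2S,3R)-4-bromo-3-(3,5-dimethoxyphenyl)-6-methoxy-2-(4-methoxyphenyl)-2,3-dihydrobenzofuran (cis) | Brc1cc(OC)cc2c1[C@@H](c1cc(OC)cc(OC)c1)[C@@H](c1ccc(OC)cc1)O2 | intermediate
37 | 5-bromo-2-hydroxybenzaldehyde | O=Cc1cc(Br)ccc1O | starting material
38 | 5-bromo-2-(4-methoxybenzyloxy)benzaldehyde | COc1ccc(COc2ccc(Br)cc2C=O)cc1 | intermediate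
39 | aryllithium from 36 | [Li]c1cc(OC)cc2c1[C@@H](c1cc(OC)cc(OC)c1)[C@@H](c1ccc(OC)cc1)O2 | intermediate
40 | diaryl carbinol (mixture at the carbinol carbon) | OC(c1cc(Br)ccc1OCc1ccc(OC)cc1)c1cc(OC)cc2c1[C@@H](c1cc(OC)cc(OC)c1)[C@@H](c1ccc(OC)cc1)O2 | intermediate
41 | diaryl ketone | O=C(c1cc(Br)ccc1OCc1ccc(OC)cc1)c1cc(OC)cc2c1[C@@H](c1cc(OC)cc(OC)c1)[C@@H](c1ccc(OC)cc1)O2 | intermediate
42 | hydrazone of 41 | NN=C(c1cc(Br)ccc1OCc1ccc(OC)cc1)c1cc(OC)cc2c1[C@@H](c1cc(OC)cc(OC)c1)[C@@H](c1ccc(OC)cc1)O2 | intermediate
43 | diaryldiazomethane from 42 | [N-]=[N+]=C(c1cc(Br)ccc1OCc1ccc(OC)cc1)c1cc(OC)cc2c1[C@@H](c1cc(OC)cc(OC)c1)[C@@H](c1ccc(OC)cc1)O2 | intermediate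
44 | cis,cis bromide, (2S,3R) in both dihydrobenzofurans | Brc1ccc2c(c1)[C@@H](c1cc(OC)cc3c1[C@@H](c1cc(OC)cc(OC)c1)[C@@H](c1ccc(OC)cc1)O3)[C@@H](c1ccc(OC)cc1)O2 | intermediate
45 | trans,trans bromide, (2R,3R) in both dihydrobenzofurans | Brc1ccc2c(c1)[C@@H](c1cc(OC)cc3c1[C@@H](c1cc(OC)cc(OC)c1)[C@H](c1ccc(OC)cc1)O3)[C@H](c1ccc(OC)cc1)O2 | intermediate
46 | aryllithium from 45 | [Li]c1ccc2c(c1)[C@@H](c1cc(OC)cc3c1[C@@H](c1cc(OC)cc(OC)c1)[C@H](c1ccc(OC)cc1)O3)[C@H](c1ccc(OC)cc1)O2 | intermediate
47 | arylzinc bromide from 45 | Br[Zn]c1ccc2c(c1)[C@@H](c1cc(OC)cc3c1[C@@H](c1cc(OC)cc(OC)c1)[C@H](c1ccc(OC)cc1)O3)[C@H](c1ccc(OC)cc1)O2 | intermediate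
48 | coupled diacetate (C-a R, C-b R, C-c S, C-d R; lower rings 2R,3R) | COc1ccc([C@@H]2c3c(OC)cc(OC)cc3[C@@H]3c4c(cc(OC(C)=O)cc4[C@H]2OC(C)=O)O[C@H]3c2ccc3c(c2)[C@@H](c2cc(OC)cc4c2[C@@H](c2cc(OC)cc(OC)c2)[C@H](c2ccc(OC)cc2)O4)[C@H](c2ccc(OC)cc2)O3)cc1 | intermediate
49 | octamethyl ether of the target (free ring B phenol, free C-c hydroxyl) | COc1ccc([C@@H]2c3c(OC)cc(OC)cc3[C@@H]3c4c(cc(O)cc4[C@H]2O)O[C@H]3c2ccc3c(c2)[C@@H](c2cc(OC)cc4c2[C@@H](c2cc(OC)cc(OC)c2)[C@H](c2ccc(OC)cc2)O4)[C@H](c2ccc(OC)cc2)O3)cc1 | intermediate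
50 | CNP0132116.1 | Oc1ccc([C@@H]2c3c(O)cc(O)cc3[C@@H]3c4c(cc(O)cc4[C@H]2O)O[C@H]3c2ccc3c(c2)[C@@H](c2cc(O)cc4c2[C@@H](c2cc(O)cc(O)c2)[C@H](c2ccc(O)cc2)O4)[C@H](c2ccc(O)cc2)O3)cc1 | target

**Step count.** Total: 27 steps. Longest linear sequence: 14 steps (steps 4–14, then 25–27).

**Steps most likely to fail**

Step 13. The hindered triaryl alkene may be hydroborated slowly or with poor facial selectivity, and the base equilibration at C-b may stop at a mixture or favour the wrong epimer. The fallback fixes C-b and C-d first and lets them direct the hydroboration. It sets out from alkene lactone 23, which is reduced with i-Bu2AlH and acetylated in situ (Ac2O, pyridine, DMAP) to the racemic alkene lactol diacetate F1. Union of F1 with arylzinc bromide 47 under BF3·OEt2 should give the trans-dihydrobenzofuran alkene acetate F2 together with the diastereomer from the other enantiomer of F1, and the two are separated by chromatography. Hydroboration of F2 with BH3·THF should take place on the open outer face of the folded ring system, anti to the pseudo-axial C-b hydrogen; NaOH/H2O2 then oxidises the borane and cleaves the aryl acetate. The route is rejoined at 49.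

Step 25. The oxocarbenium ion may lose the C-b proton and aromatise to the benzofuran, or the hindered arylzinc may transfer too slowly. The fallback replaces cation arylation by carbonyl addition and ring closure. It sets out from hydroxy lactone 26, which is reduced with i-Bu2AlH at −78 °C and worked up without acetylation to the lactol F3. After deprotonation of its hydroxyls with NaH, the organocerium reagent made from aryllithium 46 and CeCl3 adds to the open hydroxy aldehyde form to give the triol F4 as a carbinol mixture. Catalytic PPTS then ionises the 4-alkoxybenzylic carbinol and the neighbouring ring B phenol closes the trans-dihydrobenzofuran. The route is rejoined at 49.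

Step 27. The Lewis acid may open the ring C dihydrofuran and let ring E capture the cation in a Friedel–Crafts closure, or may ionise the C-c carbinol. The fallback changes from electrophilic to nucleophilic dealkylation in basic medium: 49 is heated with excess MeMgI as a solvent-free melt (about 160 °C), in which phenols and the carbinol are held as magnesium salts and no carbocation is generated, and acidic work-up gives 50 directly. No new compound is involved.

**Further compounds**

F1 | step 13 | alkene lactol diacetate (racemic) | CC(=O)OC1Oc2cc(OC(C)=O)cc3C=C(c4ccc(OC)cc4)c4c(OC)cc(OC)cc4C1c23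
F2 | step 13 | alkene-coupled aryl acetate (C-b R, C-d R) | COc1ccc(C=2c3c(OC)cc(OC)cc3[C@@H]3c4c(cc(OC(C)=O)cc4C=2)O[C@H]3c2ccc3c(c2)[C@@H](c2cc(OC)cc4c2[C@@H](c2cc(OC)cc(OC)c2)[C@H](c2ccc(OC)cc2)O4)[C@H](c2ccc(OC)cc2)O3)cc1
F3 | step 25 | lactol of 26 | COc1ccc([C@@H]2c3c(OC)cc(OC)cc3[C@@H]3c4c(cc(O)cc4[C@H]2O)OC3O)cc1
F4 | step 25 | ring-opened triol (carbinol mixture at C-d) | COc1ccc([C@@H]2c3c(OC)cc(OC)cc3[C@@H](C(O)c3ccc5c(c3)[C@@H](c3cc(OC)cc6c3[C@@H](c3cc(OC)cc(OC)c3)[C@H](c3ccc(OC)cc3)O6)[C@H](c3ccc(OC)cc3)O5)c4c(cc(O)cc4[C@H]2O)O)cc1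
F0 | step 27 | none | none
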